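## Compound numbers used throughout

1 6-methoxynaphthalen-2-ol · 2 its tosylate · 3 3-chloropropanoyl chloride · 4 chloro ketone · 5 aryl vinyl ketone (not isolated) · 6 dihydrophenalenone tosylate · 7 naphthol · 8 hydroxy aldehyde · 9 aryl triflate · 10 naphthalene-1,8-diol · 11 acetal · 12 cyclopentenone boronate · 13 3-arylcyclopentenone · 14 dioxinylium salt (not isolated) · 15 benzylic cation (not isolated) · 16 flat enone (key-step precursor) · 17 epoxy ketone (key-step product) · 18 hydroxy ketone · 19 triethylsilyl ether · 20 bis(silyl enol ether) · 21 bis-enone · 22 phenol · 23 spiropreussione B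

## Analysis of the target

Spiropreussione B (23) is built on a 9-hydroxy-1H-phenalen-1-one (rings A to C: C1 carbonyl, C2=C3, peri hydroxyl at C9). Its C5–C6 bond is one edge of a five-membered carbocycle (ring D), completed by a spiro ketal carbon on C6, a methine, and a tertiary carbinol carbon on C5. The ketal is closed by both oxygens of a naphthalene-1,8-diol, and the methine and carbinol carbons are also C5 and C4 of a cyclopent-2-en-1-one (ring E) whose carbonyl is bonded to the methine. These two adjacent ring-fusion carbons are the only stereocentres, S at the methine and R at the carbinol; two fused five-membered rings can only be cis, so one absolute element has to be set. The hydroxyl is beta to the ring E ketone (retro-aldol on the alkoxide, and dehydration to a flat enone while ring E is saturated), and the ketal oxygens are also beta to that ketone, so an enolate at the methine can expel aryloxide. The hydroxyphenalenone is a vinylogous acid, a Michael acceptor and a photosensitiser, and the dioxygenated naphthalene of the ketal is the most nucleophilic arene present, which rules out electrophilic aromatic chemistry once it is installed. The hard points are the congested ketal carbon between two arenes, the absolute configuration of a tertiary benzylic carbinol, and the timing of ring A. The route rests on one feature: the fusion bond is the alpha,beta bond of the ring E ketone with the oxygen on the aryl-bearing beta carbon, the pattern of a reductively opened alpha,beta-epoxy ketone, which leads back to a planar, achiral tetrasubstituted enone.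

## Retrosynthetic reasoning

23 ⇒ 22 ⇒ 21. The O–Si bond at the carbinol and the O–CH3 bond at C9 are cut last. The carbinol is kept as a silyl ether because its alkoxide would undergo retro-aldol cleavage. The phenol is kept as a methyl ether because it must survive the acid used to build ring A, and because a free peri hydroxyl would let the ring A ketone bind a primary amine catalyst as a hydrogen-bonded imine.

21 ⇒ 20 ⇒ 19. Both enone double bonds (C2=C3 of ring A and the ring E alkene) are taken back to saturated ketones. Neither acceptor then exists while a nucleophilic oxidant and a one-electron reductant are in use, and both are installed in one pair of operations. The forward reaction has to enolise the cyclopentanone away from the ring fusion.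

19 ⇒ 18 ⇒ 17. After removal of the silyl group, the C–H bond at the methine is traced to a C–O bond. The forward step cleaves the C–O bond alpha to the ketone, keeps the oxygen on the benzylic carbon, and protonates the alpha carbon, which can only give the cis fusion.

17 ⇒ 16. Both C–O bonds of the oxirane are cut. This is the only stereochemical event of the route: 16 is flat and achiral, so no configuration has to be carried or protected before this point.

16 ⇒ 13 (through 14 and 15). Ring D is opened at the bond between the ketal carbon and the enone alpha carbon. The cut is placed there because the ketal carbon is then an aldehyde-derived acetal, which is easy to make, and the congested quaternary centre is closed intramolecularly. The closure is designed to use the neutral enone, not an enol derivative: an enol derivative would offer the ring CH2 on the other side of the aryl-bearing carbon as a second five-ring-forming nucleophile, and any enolate at the alpha carbon could expel a ketal oxygen.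

13 ⇒ 11 + 12. The aryl–alkenyl bond at C5 is cut to an aryl triflate and an alkenylboronate. A palladium-catalysed coupling is needed because the ring A ketone excludes organolithium chemistry.

11 ⇒ 9 + 10, and 9 ⇒ 8 ⇒ 7. The two acetal C–O bonds go back to an aldehyde and diol 10. The triflate goes back to a naphthol, whose hydroxyl also directs the formyl carbon to the adjacent alpha position C6. One oxygen thus provides both handles on neighbouring carbons.

7 ⇒ 6 ⇒ 4 + … ⇒ 2 + 3 ⇒ 1. Ring A is cut at its two aryl–carbon bonds (acyl carbon to C9a, CH2 to C3a) and is therefore built first, on a simple naphthalene. After 10 has been introduced, its electron-rich naphthalene would compete for any acylating agent, and the ketal, silyl ether and enone would not survive the acid. The sulfonate in 2 steers the acylation into the methoxy ring and later releases the naphthol.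

## Alternatives that were turned down

Alternative 1: Ring D of the indenol A1 is cut at the bond from the arene to the oxygen-bearing alkene carbon and at the bond from the acetyl-bearing alkene carbon to the carbinol carbon. This gives the ortho-bromoaryl keto acetal A2 and the naphthyloxy ynone A3. In the forward step a zerovalent nickel catalyst with a chiral phosphine–oxazoline ligand and a metal reductant inserts into the C–Br bond of A2, adds across A3 and adds the alkenyl nickel to the ketone.
- For: it is convergent, and it sets the tertiary carbinol by a catalytic ketone addition of an established kind. On that point it is stronger than an epoxidation of a tetrasubstituted enone.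
- Against: the regiochemistry of insertion into an alkyne that carries both an oxygen and an acyl group is uncertain. A1 still lacks the ketal (acetal removal on the second naphthol oxygen, then conjugate addition to the vinylogous ester) and ring E (unmasking the aldehyde, aldol condensation with the acetyl group). The methine centre appears only then, next to a free tertiary carbinol prone to retro-aldol cleavage.
- Comparison: the chosen plan offers the complete skeleton and ketal before any stereocentre exists, and fewer operations after the stereo-defining step.

Alternative 2: Ring E is traced back to the dichlorocyclobutanone A4, which is cut at the bond from the ring-fusion CH to the carbonyl carbon and at the bond from the ether-bearing carbon to the dichloromethylene carbon. The precursors are the spiroketal indenyl enol ether A5, which carries a chiral 1-arylethyl group on oxygen (enantiomer as required for the ring-fusion configuration of A4), and dichloroketene A6.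
- For: the cycloaddition of A6 to enol ethers is dependable, its regiochemistry follows from polarity, the cis fusion is automatic, and auxiliaries of this type give predictable face selection. In predictability of the stereo-defining step it is stronger.
- Against: the auxiliary is stoichiometric. A4 needs a one-carbon ring expansion, removal of two chlorines, cleavage of a tertiary benzylic ether under acid (ionisation at the carbinol), and desaturation. A5 itself requires ketalisation of a conjugated indenone.
- Comparison: the chosen plan is catalytic in chirality and several steps shorter on ring E.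

Alternative 3: The silyl-protected core A7 is cut at the bond between the ketal carbon and the ring-fusion CH. The ketal carbon comes from a dioxinylium ion generated from the aryl methyl orthoester in A8, and the CH is the alpha-prime carbon of the 4-aryl-4-silyloxycyclopentenone in A8. In the forward step a silyl triflate and a hindered amine ionise the orthoester and form the cross-conjugated dienol ether, which closes ring D.
- For: only the alpha-prime carbon can close a five-membered ring, so the closure is regiochemically unambiguous, and A7 already carries the enone and the protected carbinol. In step economy after ring closure it is stronger, since no epoxidation, reduction or desaturation of ring E is needed.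
- Against: A8 must already hold an enantioenriched tertiary aryl carbinol, which means an enantioselective aryl addition or a resolution. That centre is an allylic, benzylic silyl ether exposed to a silyl triflate.
- Comparison: the chosen plan sets configuration last, on a flat compound, by face-selective oxidation.

All three were drawn on a naphthalene without ring A and would need the same early annulation.

Key step: step 10

Assumption: the sense of induction of the amine catalyst in step 10 cannot be derived for a tetrasubstituted enone, so the pseudo-enantiomer that delivers epoxide 17 is chosen by a first trial; boronate 12 is taken as a purchasable reagent.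

## Route

Step 1
Reactants: 1 6-methoxynaphthalen-2-ol
Product: 2 6-methoxynaphthalen-2-yl 4-methylbenzenesulfonate
Conditions: TsCl, Et3N, DMAP (cat.), CH2Cl2, 0 °C to rt
Reagents that add atoms: 4-methylbenzenesulfonyl chloride, Cc1ccc(cc1)S(=O)(=O)Cl
Why: O-Sulfonylation of the naphthol; the tosylate deactivates its own ring so that the Friedel–Crafts chemistry is confined to the methoxy ring, survives Lewis and Brønsted acid, and is later removed by hydroxide.

Step 2
Reactants: 2 6-methoxynaphthalen-2-yl 4-methylbenzenesulfonate; 3 3-chloropropanoyl chloride
Product: 4 5-(3-chloropropanoyl)-6-methoxynaphthalen-2-yl 4-methylbenzenesulfonate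
Conditions: AlCl3 (1.3 equiv), CH2Cl2, 0 °C
Reagents that add atoms: none
Why: Friedel–Crafts acylation; C5 is the alpha position ortho to the methoxy group of the only activated ring, the kinetic site of 2-alkoxynaphthalenes, and a short reaction at 0 °C should leave the methyl ether intact.

Step 3
Reactants: 4 5-(3-chloropropanoyl)-6-methoxynaphthalen-2-yl 4-methylbenzenesulfonate
Product: 6 9-methoxy-1-oxo-2,3-dihydro-1H-phenalen-5-yl 4-methylbenzenesulfonate, via aryl vinyl ketone 5 (not isolated)
Conditions: CF3SO3H, ClCH2CH2Cl, 60 °C
Reagents that add atoms: none
Why: The acid should eliminate HCl to the protonated aryl vinyl ketone, which alkylates the peri carbon in an intramolecular Friedel–Crafts conjugate addition (the classical perinaphthanone closure, six-membered, no other carbon within reach). A non-sulfonating acid is chosen because of the electron-rich ring.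

Step 4
Reactants: 6 9-methoxy-1-oxo-2,3-dihydro-1H-phenalen-5-yl 4-methylbenzenesulfonate
Product: 7 5-hydroxy-9-methoxy-2,3-dihydro-1H-phenalen-1-one
Conditions: KOH, MeOH/THF/H2O, 60 °C, argon; aq HCl
Reagents that add atoms: none
Why: Saponification of the aryl sulfonate by attack of hydroxide at sulfur releases the naphtholate; air is excluded to prevent base-mediated autoxidation of the dihydrophenalenone.

Step 5
Reactants: 7 5-hydroxy-9-methoxy-2,3-dihydro-1H-phenalen-1-one
Product: 8 5-hydroxy-9-methoxy-1-oxo-2,3-dihydro-1H-phenalene-6-carbaldehyde
Conditions: Cl2CHOMe, TiCl4, CH2Cl2, 0 °C; H2O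
Reagents that add atoms: dichloromethyl methyl ether, COC(Cl)Cl; water, O
Why: Rieche formylation of a phenol; the titanium naphtholate directs the electrophile to the ortho alpha position C6 (as C1 in 2-naphthol), ring C is deactivated by its ketone, and aqueous work-up hydrolyses the chloro ether to the aldehyde.

Step 6
Reactants: 8 5-hydroxy-9-methoxy-1-oxo-2,3-dihydro-1H-phenalene-6-carbaldehyde
Product: 9 6-formyl-9-methoxy-1-oxo-2,3-dihydro-1H-phenalen-5-yl trifluoromethanesulfonate
Conditions: Tf2O, pyridine, CH2Cl2, 0 °C
Reagents that add atoms: trifluoromethanesulfonic anhydride, O=S(=O)(OS(=O)(=O)C(F)(F)F)C(F)(F)F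
Why: O-Triflation of the acidic ortho-formyl naphthol turns the directing oxygen into the leaving group for cross-coupling.

Step 7
Reactants: 9 6-formyl-9-methoxy-1-oxo-2,3-dihydro-1H-phenalen-5-yl trifluoromethanesulfonate; 10 naphthalene-1,8-diol
Product: 11 9-methoxy-6-(naphtho[1,8-de][1,3]dioxin-2-yl)-1-oxo-2,3-dihydro-1H-phenalen-5-yl trifluoromethanesulfonate
Conditions: TsOH·H2O (cat.), toluene, reflux, Dean–Stark trap
Reagents that add atoms: none
Why: Acid-catalysed acetalisation with azeotropic removal of water; the aromatic aldehyde closes the six-membered dioxine readily, whereas the hindered ketone conjugated to the methoxy group should not react in the time needed.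

Step 8
Reactants: 11 9-methoxy-6-(naphtho[1,8-de][1,3]dioxin-2-yl)-1-oxo-2,3-dihydro-1H-phenalen-5-yl trifluoromethanesulfonate; 12 3-(4,4,5,5-tetramethyl-1,3,2-dioxaborolan-2-yl)cyclopent-2-en-1-one
Product: 13 3-[9-methoxy-6-(naphtho[1,8-de][1,3]dioxin-2-yl)-1-oxo-2,3-dihydro-1H-phenalen-5-yl]cyclopent-2-en-1-one
Conditions: PdCl2(dppf) (5 mol %), K3PO4, 1,4-dioxane/H2O, 80 °C
Reagents that add atoms: none
Why: Suzuki–Miyaura coupling of an aryl triflate with an alkenylboronate; it attaches the five-carbon ring at C5 without organolithium reagents, which the ring A ketone would not tolerate.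

Step 9
Reactants: 13 3-[9-methoxy-6-(naphtho[1,8-de][1,3]dioxin-2-yl)-1-oxo-2,3-dihydro-1H-phenalen-5-yl]cyclopent-2-en-1-one
Product: 16 spiroketal enone (flat achiral key-step precursor), via dioxinylium tetrafluoroborate 14 (not isolated), via benzylic cation 15 (not isolated)
Conditions: Ph3CBF4 (1.1 equiv), ClCH2CH2Cl, 25 to 60 °C; aq NaHCO3
Reagents that add atoms: none
Why: Proposed new method: hydride abstraction from the acetal carbon by the trityl cation (the known route to 1,3-dioxolan-2-ylium and 1,3-benzodioxolium salts) gives 14, which is attacked by the enone alkene through its alpha carbon, the only sp2 carbon able to reach the cation in a five-membered transition state, to give the tertiary cation 15 stabilised by the methoxynaphthalene; loss of the ring-fusion proton gives the conjugated enone, and the HBF4 released keeps proton loss reversible so that the conjugated isomer accumulates. The closest known reaction type is the acid-mediated 5-endo cyclisation of ortho-alkenyl benzylic cations to indenes; no enol or enolate is formed, so the ring CH2 never becomes nucleophilic and the ketal is not exposed to beta-elimination.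

Step 10
Reactants: 16 spiroketal enone (flat achiral key-step precursor)
Product: 17 cis alpha,beta-epoxy ketone
Conditions: 9-amino-9-deoxy-epi-quinidine or 9-amino-9-deoxy-epi-quinine (20 mol %, whichever leads to 17), CF3CO2H (40 mol %), 50% aq H2O2 (3 equiv), 1,4-dioxane, 35 °C
Reagents that add atoms: hydrogen peroxide, OO
Why: The primary amine of the catalyst condenses with the ring E carbonyl of 16 to an iminium ion, which activates the tetrasubstituted alkene and sits next to the protonated quinuclidine that holds the peroxide by hydrogen bonding. Hydrogen peroxide adds to the aryl-bearing beta carbon, which forms the first C–O bond and fixes that quaternary centre on the face the catalyst leaves open. The beta-hydroperoxy enamine then closes by 3-exo-tet attack of its alpha carbon on the proximal oxygen with loss of water, which forms the second C–O bond and the oxirane and places the alpha centre on the same face. The closest known reaction is the amine-salt-catalysed Weitz–Scheffer epoxidation of cyclic enones with aqueous hydrogen peroxide, and the racemic base-mediated version is routine for 2,3-disubstituted cyclopentenones; the tetrasubstituted, aryl-conjugated alkene is an extension in steric demand, not in kind. Chemoselectivity comes from the substrate: the enone is the only electron-poor alkene, the naphthalenes are inert to a nucleophilic oxidant, and the peri-methoxy aryl ketone cannot form a conjugated iminium ion. The selectivity that matters is enantioface selection, which is catalyst-controlled because 16 is flat and achiral. Closure on the weak O–O bond should outrun loss of a ketal aryloxide from the same enamine.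

Step 11
Reactants: 17 cis alpha,beta-epoxy ketone
Product: 18 cis-fused beta-hydroxy ketone
Conditions: SmI2 (2.2 equiv), THF/MeOH, −90 °C
Reagents that add atoms: none
Why: Reductive cleavage of an alpha,beta-epoxy ketone by divalent samarium: electron transfer to the ketone, scission of the C–O bond at the alpha carbon and protonation of the samarium enolate by methanol keep the oxygen on the benzylic carbon, and two fused five-membered rings can only be cis, so the new C–H is set by the carbinol. At −90 °C the cleavage should outrun electron transfer to the aryl ketone and loss of aryloxide from the enolate.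

Step 12
Reactants: 18 cis-fused beta-hydroxy ketone
Product: 19 triethylsilyl ether of 18
Conditions: Et3SiOTf, 2,6-lutidine, CH2Cl2, −78 °C
Reagents that add atoms: triethylsilyl trifluoromethanesulfonate, CC[Si](CC)(CC)OS(=O)(=O)C(F)(F)F
Why: Silylation of the hindered tertiary alcohol with a silyl triflate and a non-nucleophilic base; the ether prevents retro-aldol cleavage of the alkoxide in the next step, and the low temperature avoids enolisation toward the ring-fusion carbon.

Step 13
Reactants: 19 triethylsilyl ether of 18
Product: 20 bis(trimethylsilyl enol ether)
Conditions: LDA (2.5 equiv), Me3SiCl (5 equiv, in situ), THF, −78 °C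
Reagents that add atoms: chlorotrimethylsilane, C[Si](C)(C)Cl
Why: Kinetic deprotonation with in situ silylation; the cyclopentanone loses a proton from its CH2 (the ring-fusion CH is hindered, and its enolate would have a beta leaving group), the ring A ketone from C2, and both enolates are trapped as they form.

Step 14
Reactants: 20 bis(trimethylsilyl enol ether)
Product: 21 bis-enone (9-methoxyphenalenone and cyclopentenone, triethylsilyl ether)
Conditions: Pd(OAc)2 (2.5 equiv), MeCN, 25 to 40 °C, dark
Reagents that add atoms: none
Why: Twofold Saegusa–Ito oxidation; each silyl enol ether gives an oxa-allyl palladium species that undergoes beta-hydride elimination, which installs C2=C3 of ring A and the ring E double bond in one operation while zerovalent palladium precipitates. Light is excluded because the phenalenone sensitises singlet oxygen.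

Step 15
Reactants: 21 bis-enone (9-methoxyphenalenone and cyclopentenone, triethylsilyl ether)
Product: 22 9-hydroxyphenalenone triethylsilyl ether
Conditions: MgI2·OEt2, toluene, 40 °C; aq NH4Cl
Reagents that add atoms: none
Why: Chelation-assisted ether cleavage; magnesium binds the C1 carbonyl and the peri methoxy oxygen of the vinylogous ester and iodide removes the methyl group by SN2, and no other ether in 21 can form such a chelate.

Step 16
Reactants: 22 9-hydroxyphenalenone triethylsilyl ether
Product: 23 spiropreussione B
Conditions: HF·pyridine, THF, 0 °C
Reagents that add atoms: none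
Why: Fluoride-mediated cleavage of the tertiary silyl ether under buffered acidic conditions, which avoid the alkoxide and hence retro-aldol cleavage; the stereocentres are not touched.

## Compound list

In 16 to 23, ring D is the five-membered ring C6–ketal carbon–C(alpha)–C(beta)–C5 on the phenalene. The ketal carbon is C2 of a naphtho[1,8-de][1,3]dioxine. C(alpha) and C(beta) are also the carbons next to the carbonyl and one further along in ring E.

1 | 6-methoxynaphthalen-2-ol | COc1ccc2cc(O)ccc2c1 | starting material
2 | 6-methoxynaphthalen-2-yl 4-methylbenzenesulfonate | COc1ccc2cc(OS(=O)(=O)c3ccc(C)cc3)ccc2c1 | intermediate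
3 | 3-chloropropanoyl chloride | O=C(Cl)CCCl | starting material
4 | 5-(3-chloropropanoyl)-6-methoxynaphthalen-2-yl 4-methylbenzenesulfonate | COc1ccc2cc(OS(=O)(=O)c3ccc(C)cc3)ccc2c1C(=O)CCCl | intermediate
5 | 6-methoxy-5-(prop-2-enoyl)naphthalen-2-yl 4-methylbenzenesulfonate (not isolated) | COc1ccc2cc(OS(=O)(=O)c3ccc(C)cc3)ccc2c1C(=O)C=C | intermediate
6 | 9-methoxy-1-oxo-2,3-dihydro-1H-phenalen-5-yl 4-methylbenzenesulfonate | O=C1CCc2cc(OS(=O)(=O)c4ccc(C)cc4)cc3ccc(OC)c1c23 | intermediate
7 | 5-hydroxy-9-methoxy-2,3-dihydro-1H-phenalen-1-one | O=C1CCc2cc(O)cc3ccc(OC)c1c23 | intermediate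
8 | 5-hydroxy-9-methoxy-1-oxo-2,3-dihydro-1H-phenalene-6-carbaldehyde | O=C1CCc2cc(O)c(C=O)c3ccc(OC)c1c23 | intermediate
9 | 6-formyl-9-methoxy-1-oxo-2,3-dihydro-1H-phenalen-5-yl trifluoromethanesulfonate | O=C1CCc2cc(OS(=O)(=O)C(F)(F)F)c(C=O)c3ccc(OC)c1c23 | intermediate
10 | naphthalene-1,8-diol | Oc1cccc2cccc(O)c12 | starting material
11 | 9-methoxy-6-(naphtho[1,8-de][1,3]dioxin-2-yl)-1-oxo-2,3-dihydro-1H-phenalen-5-yl trifluoromethanesulfonate | O=C1CCc2cc(OS(=O)(=O)C(F)(F)F)c(C4Oc5cccc6cccc(O4)c56)c3ccc(OC)c1c23 | intermediate
12 | 3-(4,4,5,5-tetramethyl-1,3,2-dioxaborolan-2-yl)cyclopent-2-en-1-one | O=C1CCC(B2OC(C)(C)C(C)(C)O2)=C1 | starting material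
13 | 3-[9-methoxy-6-(naphtho[1,8-de][1,3]dioxin-2-yl)-1-oxo-2,3-dihydro-1H-phenalen-5-yl]cyclopent-2-en-1-one | O=C1CCc2cc(C4=CC(=O)CC4)c(C5Oc6cccc7cccc(O5)c67)c3ccc(OC)c1c23 | intermediate
14 | naphtho[1,8-de][1,3]dioxin-2-ylium tetrafluoroborate of 13, cation at the former acetal carbon (not isolated) | O=C1CCc2cc(C4=CC(=O)CC4)c(C5=[O+]c6cccc7cccc(O5)c67)c3ccc(OC)c1c23.F[B-](F)(F)F | intermediate
15 | ring D closed, tertiary benzylic cation at C(beta), tetrafluoroborate, racemic at C(alpha) (not isolated) | O=C1CCc2cc3c(c4ccc(OC)c1c24)C1(Oc2cccc4cccc(O1)c24)C1C(=O)CC[C+]31.F[B-](F)(F)F | intermediate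
16 | spiroketal enone: 9-methoxy-2,3-dihydro-1H-phenalen-1-one with ring D fused at C5–C6, C(alpha)=C(beta) shared with a cyclopent-2-en-1-one whose carbonyl is on C(alpha); achiral | O=C1CCc2cc3c(c4ccc(OC)c1c24)C1(Oc2cccc4cccc(O1)c24)C1=C3CCC1=O | intermediate
17 | alpha,beta-epoxy ketone of 16, oxirane across C(alpha)–C(beta) on the face that becomes the hydroxyl face of 23 | O=C1CCc2cc3c(c4ccc(OC)c1c24)C1(Oc2cccc4cccc(O1)c24)[C@]15O[C@@]35CCC1=O | intermediate
18 | cis-fused beta-hydroxy ketone, S at the C(alpha) methine, R at the C(beta) carbinol, H and OH cis | O=C1CCc2cc3c(c4ccc(OC)c1c24)C1(Oc2cccc4cccc(O1)c24)[C@@H]1C(=O)CC[C@]31O | intermediate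
19 | triethylsilyl ether of 18 | O=C1CCc2cc3c(c4ccc(OC)c1c24)C1(Oc2cccc4cccc(O1)c24)[C@@H]1C(=O)CC[C@]31O[Si](CC)(CC)CC | intermediate
20 | bis(trimethylsilyl enol ether) of 19 (ring A C1=C2 and ring E toward its CH2) | C[Si](C)(C)OC1=CCc2cc3c(c4ccc(OC)c1c24)C1(Oc2cccc4cccc(O1)c24)[C@@H]1C(O[Si](C)(C)C)=CC[C@]31O[Si](CC)(CC)CC | intermediate
21 | 9-methoxyphenalen-1-one with ring E cyclopentenone, triethylsilyl ether | O=C1C=Cc2cc3c(c4ccc(OC)c1c24)C1(Oc2cccc4cccc(O1)c24)[C@@H]1C(=O)C=C[C@]31O[Si](CC)(CC)CC | intermediate
22 | triethylsilyl ether of spiropreussione B | O=C1C=Cc2cc3c(c4ccc(O)c1c24)C1(Oc2cccc4cccc(O1)c24)[C@@H]1C(=O)C=C[C@]31O[Si](CC)(CC)CC | intermediate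
23 | spiropreussione B | O=C1C=Cc2cc3c(c4ccc(O)c1c24)C1(Oc2cccc4cccc(c24)O1)[C@@H]1C(=O)C=C[C@]31O | target

## Step count and least certain steps

Total: 16 steps. Longest linear sequence: 16 steps (1 to 23); 3, 10 and 12 enter as purchased reagents.

Step 9 (labelled step). Hydride abstraction at the hindered acetal carbon may be slow. The stabilised cation may fail to engage the acyl-deactivated alkene. Acid-promoted enolisation could open a competing closure through the ring CH2, and proton loss from the cation could stop at the deconjugated alkene. The fallback uses known reaction types and sets out from 11. Hydride abstraction with Ph3CBF4 gives the dioxinylium tetrafluoroborate F1, which is captured in the same flask at the 2-position of cyclopentane-1,3-dione, a symmetric carbon nucleophile with no regiochemical choice, to give the 2-substituted 3-hydroxycyclopent-2-enone F2. Triflation of the enol (Tf2O, Et3N, −78 °C) gives the aryl and alkenyl bis-triflate F3. A Stille–Kelly closure (Pd(PPh3)4, Me6Sn2, LiCl, 1,4-dioxane, 100 °C) joins the two triflate-bearing carbons and returns to the route at 16.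

Step 10 (key step). Iminium formation at a ketone flanked by a quaternary carbon may be slow, and face selection on a tetrasubstituted alkene may be poor. The amine can be lost by N-oxidation, and the peroxy enamine can expel a ketal aryloxide instead of closing. The fallback relays chirality from a carbonyl reduction and sets out from 16. Corey–Bakshi–Shibata reduction with (R)-2-methyl-CBS-oxazaborolidine and BH3·SMe2 reduces both ketones; the ring E carbonyl is differentiated by its fully substituted alkene carbon against a CH2, and the product is the allylic and benzylic diol F4. VO(acac)2 and t-BuOOH epoxidise the tetrasubstituted alkene on the face of the allylic hydroxyl to give the epoxy diol F5. Dess–Martin oxidation of both carbinols returns to the route at 17; the configuration at the ring A carbinol is lost there and is of no consequence.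

Step 11. Electron transfer to the ring A aryl ketone may compete, the samarium enolate may expel a ketal aryloxide, and the aldol product may dehydrate back to the flat enone. The fallback avoids a strongly reducing metal and sets out from 16. Copper-catalysed enantioselective conjugate borylation (CuCl, NaOt-Bu, a chiral bisphosphine, B2pin2, MeOH, THF) installs boron on the aryl-bearing carbon and a proton on the alpha carbon, cis by ring strain, to give the beta-boryl ketone F6. Oxidation with NaBO3 with retention returns to the route at 18.

Step 14. Desaturation may be incomplete or one-sided, the palladium enolate of ring E may isomerise toward the ring fusion with loss of the silyloxy group, and the phenalenone may undergo photo-oxidation once formed. The fallback replaces beta-hydride elimination by a selenoxide elimination and sets out from 20. PhSeCl (2 equiv, THF, −78 °C) gives the bis(alpha-phenylselanyl) diketone F7. Oxidation with H2O2 and pyridine at 0 °C and syn elimination of both selenoxides returns to the route at 21.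

Step 15. The Lewis acid may open the spiroketal, which is now beta to a cross-conjugated enone. Iodide may add to the phenalenone, or the tertiary silyl ether may ionise. The fallback moves the ether cleavage to a stage without enones and sets out from 19. BCl3 (1.1 equiv, CH2Cl2, −78 °C) cleaves the methyl ether through the boron chelate of the peri-methoxy aryl ketone and gives the chelated phenol F8. LDA and Me3SiCl then give the tris(trimethylsilyl) compound F9 (aryl silyl ether and two silyl enol ethers). Pd(OAc)2 in MeCN followed by aqueous work-up, which hydrolyses the aryl silyl ether, returns to the route at 22.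

## Further compounds

F1 | step 9 | naphtho[1,8-de][1,3]dioxin-2-ylium tetrafluoroborate of 11 | O=C1CCc2cc(OS(=O)(=O)C(F)(F)F)c(C4=[O+]c5cccc6cccc(O4)c56)c3ccc(OC)c1c23.F[B-](F)(F)F
F2 | step 9 | 3-hydroxy-2-[2-aryl-naphtho[1,8-de][1,3]dioxin-2-yl]cyclopent-2-en-1-one, aryl = 9-methoxy-1-oxo-5-(triflyloxy)-2,3-dihydro-1H-phenalen-6-yl | O=C1CCc2cc(OS(=O)(=O)C(F)(F)F)c(C4(Oc5cccc6cccc(O4)c56)C4=C(O)CCC4=O)c3ccc(OC)c1c23
F3 | step 9 | enol triflate of F2 (aryl and alkenyl bis-triflate) | O=C1CCc2cc(OS(=O)(=O)C(F)(F)F)c(C4(Oc5cccc6cccc(O4)c56)C4=C(OS(=O)(=O)C(F)(F)F)CCC4=O)c3ccc(OC)c1c23
F4 | step 10 | diol from reduction of both ketones of 16 | O[C@H]1CCc2cc3c(c4ccc(OC)c1c24)C1(Oc2cccc4cccc(O1)c24)C1=C3CC[C@@H]1O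
F5 | step 10 | epoxy diol, oxirane cis to the ring E hydroxyl | O[C@H]1CCc2cc3c(c4ccc(OC)c1c24)C1(Oc2cccc4cccc(O1)c24)[C@]15O[C@@]35CC[C@@H]1O
F6 | step 11 | cis-fused beta-(pinacolboryl) ketone | O=C1CCc2cc3c(c4ccc(OC)c1c24)C1(Oc2cccc4cccc(O1)c24)[C@@H]1C(=O)CC[C@]31B1OC(C)(C)C(C)(C)O1
F7 | step 14 | bis(alpha-phenylselanyl) diketone, mixture at the selenium-bearing carbons | O=C1C([Se]c5ccccc5)Cc2cc3c(c4ccc(OC)c1c24)C1(Oc2cccc4cccc(O1)c24)[C@@H]1C(=O)C([Se]c2ccccc2)C[C@]31O[Si](CC)(CC)CC
F8 | step 15 | 9-hydroxy analogue of 19 | O=C1CCc2cc3c(c4ccc(O)c1c24)C1(Oc2cccc4cccc(O1)c24)[C@@H]1C(=O)CC[C@]31O[Si](CC)(CC)CC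
F9 | step 15 | tris(trimethylsilyl) derivative of F8 | C[Si](C)(C)OC1=CCc2cc3c(c4ccc(O[Si](C)(C)C)c1c24)C1(Oc2cccc4cccc(O1)c24)[C@@H]1C(O[Si](C)(C)C)=CC[C@]31O[Si](CC)(CC)CC
A1 | alternative 1 | 2-acetyl-3-aryloxy-1-indenol with tertiary carbinol | COc1ccc2c(c1)ccc1c2C(Oc2cccc3cccc(OCOC)c23)=C(C(C)=O)[C@]1(O)C(OC)OC
A2 | alternative 1 | 1-(1-bromo-6-methoxynaphthalen-2-yl)-2,2-dimethoxyethan-1-one | COc1ccc2c(Br)c(C(=O)C(OC)OC)ccc2c1
A3 | alternative 1 | 4-{[8-(methoxymethoxy)naphthalen-1-yl]oxy}but-3-yn-2-one | CC(=O)C#COc1cccc2cccc(OCOC)c12
A4 | alternative 2 | cis-fused dichlorocyclobutanone | COc1ccc2c(c1)ccc1c2C2(Oc3cccc4cccc(c34)O2)[C@@H]2C(=O)C(Cl)(Cl)[C@]12OC(C)c1c(C(C)C)cc(C(C)C)cc1C(C)C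
A5 | alternative 2 | spiroketal indenyl enol ether with 1-(2,4,6-triisopropylphenyl)ethyl group (the structures of A4 and A5 do not show the hand of this group) | COc1ccc2c(c1)ccc1c2C2(Oc3cccc4cccc(c34)O2)C=C1OC(C)c1c(C(C)C)cc(C(C)C)cc1C(C)C
A6 | alternative 2 | dichloroketene | O=C=C(Cl)Cl
A7 | alternative 3 | silyl-protected methoxynaphthalene core | COc1ccc2c(c1)ccc1c2C2(Oc3cccc4cccc(c34)O2)[C@@H]2C(=O)C=C[C@]12O[Si](CC)(CC)CC
A8 | alternative 3 | 4-aryl-4-(triethylsilyloxy)cyclopent-2-en-1-one with ortho methyl orthoester | O=C1C=C[C@](O[Si](CC)(CC)CC)(c2ccc3cc(OC)ccc3c2C2(OC)Oc3cccc4cccc(O2)c34)C1
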